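The numbers in the tables are simulated with made-up constants; scatter was added.

Left-handed product stops growing early: in the north-east run it reads 29.4 % at 1.00 h and 29.4 % at 5.00 h, with 20.9 % of left-handed substrate still there. I take it that the catalyst dies, so each flask gets a fixed dose of catalyst-time, proportional to its charge.

the same everywhere: left-handed substrate 0.020 M; right-handed substrate 0.020 M

| charge | coupling partner | protic impurity | free catalyst | remark | time |
|---|---|---|---|---|---|
| west | 0.040 M | 0.40 mM | 0.34 mM (in portions, 2) | run made earlier; portions every 2.0 min |  |
| north-east | 0.040 M | 0.40 mM | 1.4 mM (in portions, 2) | run made earlier; portions every 2.0 min |  |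
| flask | 0.0400 M | 0.400 mM | 0.68 mM (in portions, 2) | the portions of free catalyst follow each other after 2.0 min, the first at the start | 5.0 h |

| run | time / h | left-handed substrate / % | left-handed product / % |
|---|---|---|---|
| west | 0.417 | 39.7 | 10.6 |
| west | 0.833 | 39.0 | 11.4 |
| west | 1.33 | 39.0 | 11.3 |
| west | 2.50 | 38.1 | 10.9 |
| west | 5.00 | 38.5 | 12.4 |
| north-east | 1.00 | 20.7 | 29.4 |
| north-east | 2.00 | 20.8 | 28.6 |
| north-east | 3.00 | 20.7 | 29.6 |
| north-east | 4.00 | 21.0 | 28.4 |
| north-east | 5.00 | 20.9 | 29.4 |

(readings scatter by 0.5 percentage points)

- free catalyst is single-handed; left-handed substrate and right-handed substrate are mirror images of each other, charged as a racemate, each of them at the stated concentration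
- the analysis behind the earlier runs scatters by 0.5 percentage points, standard deviation

- how much of the left-handed substrate and right-handed substrate together has reacted by 5.0 h
- how much left-handed product there is at 5.0 h, in percent of the left-handed substrate and right-handed substrate together charged
- how much right-handed substrate there is at 5.0 h, in percent of the left-handed substrate and right-handed substrate together charged

1. The west charge is smaller than the impurity and still made product, so I let the impurity take partner, not catalyst. That is 1.00 % of the partner, which I drop.

2. Let x be the left-handed substrate left, as a fraction of its own charge. The partner charge is 2.00 times that charge, so with right-handed substrate ignored, the partner fraction left is (1 + x)/2. Integrating gives the dose D = 2 ln((1 + x)/(2x)): the dimensionless reach of the catalyst's life, had the partner stayed at its charge.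

3. Averaged readings give x = 0.777 in the west run and 0.416 in the north-east run, so D is 0.268 and 1.06. Per charge that is 0.788 mM⁻¹ and 0.759 mM⁻¹, close enough to use their mean, the dose per charge 0.773 mM⁻¹.

4. This flask gets D = 0.526, so x = 0.624 and left-handed product is 18.8 %.

5. One number is not enough: right-handed substrate was never read, so the selectivity factor stays unknown. I leave its share open, and conversion is 18.8 % plus that unread loss.

The forecast gives 18.7 %, 18.6 % and 49.9 %, saying of right-handed substrate “assume it is essentially untouched”.

The flask gives 26.8 %, 19.1 % and 42.3 %.

    coupling partner + protic impurity → quenched reagent (k = 26.0 L mol⁻¹ s⁻¹)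
    coupling partner + free catalyst + left-handed substrate → free catalyst + left-handed product (k = 40.0 L² mol⁻² s⁻¹)
    free catalyst → spent catalyst (k = 0.00190 s⁻¹)
    coupling partner + free catalyst + right-handed substrate → free catalyst + right-handed product (k = 14.0 L² mol⁻² s⁻¹)

The flask has come to rest: over the second half of the time, the change in the share of a substrate or product reaches 0 percentage points, and at 5.00 h free catalyst is 0 % and spent catalyst 100 % of the catalyst charged. Ten times the time gives 26.8 %, 19.1 % and 42.3 %, no change. The conversion beyond left-handed product is right-handed product, 7.75 %.

With 0.0027 M of free catalyst, the dose per charge gives D = 2.09 and left-handed product 39.3 %. That neighbour flask gives 37.7 %, with conversion 57.0 %.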